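The data were generated by integration with constants of no real substance; scatter was added.

all flasks: free catalyst 0.2 mol%

| flask | substrate | partner | protic impurity | remark | time |
|---|---|---|---|---|---|
| Sunday's | 0.050 M | 0.55 equiv | 0.025 M | run made earlier |  |
| Tuesday's | 0.050 M | 1.1 equiv | 0.025 M | run made earlier |  |
| Wednesday's | 0.050 M | 1.3 equiv | 0.025 M | run made earlier |  |
| Saturday's | 0.050 M | 1.8 equiv | 0.040 M | run made earlier |  |
| oak | 0.080 M | 0.590 equiv | 0.0800 M |  | 1.5 h |
| cedar | 0.050 M | 1.80 equiv | 0.0250 M |  | 1.5 h |

| run | time / min | product / % |
|---|---|---|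
| Sunday's | 8.00 | 7.7 |
| Sunday's | 20.0 | 14.8 |
| Sunday's | 40.0 | 23.3 |
| Sunday's | 60.0 | 23.8 |
| Tuesday's | 5.00 | 5.2 |
| Tuesday's | 12.0 | 12.0 |
| Tuesday's | 25.0 | 24.5 |
| Tuesday's | 60.0 | 48.2 |
| Wednesday's | 8.00 | 8.2 |
| Wednesday's | 20.0 | 20.4 |
| Wednesday's | 40.0 | 38.4 |
| Wednesday's | 60.0 | 53.0 |
| Saturday's | 8.00 | 8.5 |
| Saturday's | 20.0 | 20.7 |
| Saturday's | 40.0 | 39.6 |
| Saturday's | 60.0 | 57.2 |

(readings scatter by 0.5 percentage points)

- where the amount of substrate changes, what is given in equivalents or mol% on it follows
- no earlier run changes the charge of free catalyst; that part of a forecast is a guess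

- which of the two ends with the higher amount of product, in percent of the substrate charged ("neither" if they lie within 2 percentage points) (oak / cedar / neither)
- product at the end, in percent of the substrate charged, oak
- product at the end, in percent of the substrate charged, cedar

- 4.95 min⁻¹ is the pace, in turnovers per catalyst, read from Saturday's run: 39.6% product after 40.0 min on a loading of 0.2 mol%.
- Sunday's run stops, moving from 23.3% to 23.8% in its last interval, a step the size of the scatter. Partner is its limiting reagent. At Saturday's pace, Sunday's product amounts to a working time of 24.0 min.
- The first way to a product figure is a balance in which the whole charge of protic impurity takes an equal amount of partner at once. For Sunday's run this gives 5.00%, far less than the reading. For oak it gives no product, since partner at 0.0472 M stands below impurity at 0.0800 M. This is the way that cheats: quenching takes time.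
- The second way is a race. Counted as charge less product, Sunday's run lost 0.0156 M of partner to impurity, and this reckoning spreads that loss over the working time above. Dividing that loss by the time and by the mean values of c(partner) and c(protic impurity) gives the quench constant 0.0457 L mol⁻¹ s⁻¹, itself a reading with scatter.
- In this reckoning of my own, oak loses partner at 0.00365 M min⁻¹ to impurity and at 7.92 × 10⁻⁴ M min⁻¹ to turnover. Its partner therefore lasts 10.6 min, which is 52.5 turnovers, or 10.5% product. That short early window is the part of oak to watch.
- Cedar keeps 0.0650 M of partner beyond its impurity, above its substrate charge of 0.050 M. Full pace over 1.5 h counts to 89.1%, a figure that falling substrate can lower.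
- The forecast says cedar, with 17% for oak, above my figure, and 79% for cedar. Its ground for oak: “Oak has a large impurity excess and higher concentrations, so the side reaction takes most of the partner.”
- The flask gives cedar: 81.2% for cedar and 13.3% for oak, which lies between my figure and the forecast's.

    partner + free catalyst ⇌ catalyst intermediate A (K = 7.40 L mol⁻¹, k = 39.0 L mol⁻¹ s⁻¹)
    substrate + catalyst intermediate A → catalyst intermediate B (k = 71.0 L mol⁻¹ s⁻¹)
    catalyst intermediate B → released group + catalyst intermediate C (k = 0.110 s⁻¹)
    catalyst intermediate C → free catalyst + product (k = 2.10 s⁻¹)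
    partner + catalyst intermediate C ⇌ idle complex, settled at all times (K = 18.0 L mol⁻¹)
    partner + protic impurity → quenched reagent (k = 0.0440 L mol⁻¹ s⁻¹)

- The neighbouring flask is oak with 0.350 equiv of partner, so c(partner) starts at 0.0280 M. The same constant 0.0457 L mol⁻¹ s⁻¹ gives a quench rate of 0.00254 M min⁻¹, a partner lifetime of 8.42 min and 8.33% product. That neighbour ends at 8.93% product, with partner at 0% of its charge and 74% of its protic impurity still there.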